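**Strategy.** The chroman ring C is disconnected across O1–C2 and C3–C4. This turns resorcinol ring A into an ortho-quinone methide (O1 as carbonyl oxygen, C4 as exocyclic methylene) and C2–C3 with ring B into an arylacetaldehyde. An enamine-catalysed Michael addition/hemiacetalisation joins both in one operation: the α-carbon (C3) attacks the methide carbon (C4) under control of a chiral pyrrolidine, and the regenerated phenol oxygen O1 closes onto the aldehyde carbon C2, giving a (3S)-chroman-2-ol. The precursor pair is a base-labile 2-(tosylmethyl)phenol and a silyl-protected arylacetaldehyde that already bears the 1,1-dimethylallyl group, installed by aromatic Claisen rearrangement. Ionic deoxygenation and desilylation finish the synthesis.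

Key step: step 12

Remark: C3 of the target is read from the SMILES as S (C2 > C1' > C4 > H), the same spatial sense as in (S)-equol.

**Fragment A (ortho-quinone methide precursor)**

Step 1
Reactants: 1 2,4-dihydroxybenzaldehyde
Product: 2 2-hydroxy-4-[(triisopropylsilyl)oxy]benzaldehyde
Conditions: TIPSCl (1.05 equiv), imidazole, CH2Cl2, 0 °C to rt
Reagents that add atoms: triisopropylsilyl chloride, CC(C)[Si](Cl)(C(C)C)C(C)C
Why: The 2-OH is held in a hydrogen bond to the formyl group, so O-silylation should occur selectively at the free 4-OH.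

Step 2
Reactants: 2 2-hydroxy-4-[(triisopropylsilyl)oxy]benzaldehyde
Product: 3 2-(hydroxymethyl)-5-[(triisopropylsilyl)oxy]phenol
Conditions: NaBH4, THF/MeOH, 0 °C, neutral work-up
Reagents that add atoms: none
Why: Borohydride reduction of the aldehyde should give the salicyl alcohol, the aryl silyl ether being stable at 0 °C.

Step 3
Reactants: 3 2-(hydroxymethyl)-5-[(triisopropylsilyl)oxy]phenol
Product: 4 2-[(4-methylbenzenesulfonyl)methyl]-5-[(triisopropylsilyl)oxy]phenol
Conditions: p-TolSO2Na (1.5 equiv), AcOH, CH2Cl2, rt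
Reagents that add atoms: sodium 4-methylbenzenesulfinate, [Na+].Cc1ccc(cc1)S(=O)[O-]
Why: Acid ionises the benzylic alcohol, which is activated by the ortho-hydroxy and para-silyloxy groups, and the sulfinate captures the cation at sulfur (SN1-type sulfonylation) to give a storable quinone methide precursor.

**Fragment B (arylacetaldehyde)**

Step 4
Reactants: 5 2,3,4-trihydroxybenzaldehyde
Product: 6 4-hydroxy-2,2-diphenyl-1,3-benzodioxole-5-carbaldehyde
Conditions: Ph2CCl2 (1.2 equiv), Ph2O, 175 °C
Reagents that add atoms: dichlorodiphenylmethane, ClC(Cl)(c1ccccc1)c1ccccc1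
Why: Diphenylmethylene ketal formation should span the 3,4-catechol, because the 2-OH is chelated to the aldehyde and cannot form a five-membered ketal with a free neighbour on both sides.

Step 5
Reactants: 6 4-hydroxy-2,2-diphenyl-1,3-benzodioxole-5-carbaldehyde
Product: 7 4-methoxy-2,2-diphenyl-1,3-benzodioxole-5-carbaldehyde
Conditions: MeI, K2CO3, DMF, rt
Reagents that add atoms: iodomethane, CI
Why: Williamson methylation of the only remaining phenol fixes the 2'-methoxy group of the target.

Step 6
Reactants: 7 4-methoxy-2,2-diphenyl-1,3-benzodioxole-5-carbaldehyde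
Product: 8 3,4-dihydroxy-2-methoxybenzaldehyde
Conditions: AcOH/H2O (4:1), reflux
Reagents that add atoms: none
Why: Acid hydrolysis of the diaryl ketal through the stabilised diphenylmethyl cation should release the catechol and leave the methyl ether untouched.

Step 7
Reactants: 8 3,4-dihydroxy-2-methoxybenzaldehyde
Product: 9 3-hydroxy-2-methoxy-4-[(3-methylbut-2-en-1-yl)oxy]benzaldehyde
Conditions: prenyl bromide (1.05 equiv), NaHCO3, DMF, 40 °C
Reagents that add atoms: 1-bromo-3-methylbut-2-ene, CC(C)=CCBr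
Why: The 4-OH para to the formyl group is the more acidic phenol, so the weak base should ionise and alkylate it selectively (Williamson etherification).

Step 8
Reactants: 9 3-hydroxy-2-methoxy-4-[(3-methylbut-2-en-1-yl)oxy]benzaldehyde
Product: 11 3,4-dihydroxy-2-methoxy-5-(2-methylbut-3-en-2-yl)benzaldehyde, via ortho-dienone 10 (not isolated)
Conditions: PhNEt2, 190 °C (sealed tube, argon), short reaction time
Reagents that add atoms: none
Why: Aromatic Claisen rearrangement ([3,3]-sigmatropic) should deliver the dimethyl-substituted allyl terminus to C5, the only free ortho position, and tautomerisation of the dienone gives the 1,1-dimethylallyl phenol.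

Step 9
Reactants: 11 3,4-dihydroxy-2-methoxy-5-(2-methylbut-3-en-2-yl)benzaldehyde
Product: 12 3,4-bis[(tert-butyldimethylsilyl)oxy]-2-methoxy-5-(2-methylbut-3-en-2-yl)benzaldehyde
Conditions: TBSOTf (2.5 equiv), 2,6-lutidine, CH2Cl2, 0 °C to rt
Reagents that add atoms: tert-butyldimethylsilyl trifluoromethanesulfonate, CC(C)(C)[Si](C)(C)OS(=O)(=O)C(F)(F)F
Why: The silyl triflate should be reactive enough to silylate both catechol oxygens, including the hindered 4-OH next to the quaternary carbon, while the non-enolisable aldehyde and the alkene are inert.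

Step 10
Reactants: 12 3,4-bis[(tert-butyldimethylsilyl)oxy]-2-methoxy-5-(2-methylbut-3-en-2-yl)benzaldehyde
Product: 13 1,2-bis[(tert-butyldimethylsilyl)oxy]-3-methoxy-4-(2-methoxyethenyl)-6-(2-methylbut-3-en-2-yl)benzene (E/Z mixture)
Conditions: Ph3P(CH2OMe)Cl (1.5 equiv), KN(SiMe3)2 (1.4 equiv), THF, 0 °C; then 12, 0 °C to rt
Reagents that add atoms: (methoxymethyl)triphenylphosphonium chloride, COC[P+](c1ccccc1)(c1ccccc1)c1ccccc1.[Cl-]
Why: Wittig methoxymethylenation adds the one missing carbon (the future C2), and the non-nucleophilic amide base, used in deficit, spares the aryl silyl ethers.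

Step 11
Reactants: 13 1,2-bis[(tert-butyldimethylsilyl)oxy]-3-methoxy-4-(2-methoxyethenyl)-6-(2-methylbut-3-en-2-yl)benzene
Product: 14 2-{3,4-bis[(tert-butyldimethylsilyl)oxy]-2-methoxy-5-(2-methylbut-3-en-2-yl)phenyl}acetaldehyde
Conditions: aq. HCl (2 M), THF, 0 °C to rt; used crude
Reagents that add atoms: water, O
Why: Protonation of the enol ether at the benzylic carbon and hydrolysis of the oxocarbenium ion should give the arylacetaldehyde under conditions that aryl silyl ethers and the monosubstituted alkene tolerate.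

**Union and end game**

Step 12
Reactants: 14 2-{3,4-bis[(tert-butyldimethylsilyl)oxy]-2-methoxy-5-(2-methylbut-3-en-2-yl)phenyl}acetaldehyde; 4 2-[(4-methylbenzenesulfonyl)methyl]-5-[(triisopropylsilyl)oxy]phenol
Product: 16 (3S)-3-{3,4-bis[(tert-butyldimethylsilyl)oxy]-2-methoxy-5-(2-methylbut-3-en-2-yl)phenyl}-7-[(triisopropylsilyl)oxy]-3,4-dihydro-2H-chromen-2-ol (both C2 epimers), via ortho-quinone methide 15 (not isolated)
Conditions: (S)-α,α-diphenylprolinol trimethylsilyl ether (20 mol%), Na2CO3 (1.5 equiv), CH2Cl2/H2O (10:1), 0 °C; 4 (1.3 equiv) added in portions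
Reagents that add atoms: none
Why: Carbonate deprotonates phenol 4 and expels p-toluenesulfinate by 1,4-elimination to give ortho-quinone methide 15, while the amine condenses with 14 to an E-configured enamine; its nucleophilic carbon (future C3) adds to the exocyclic methylene of 15 (future C4) with re-aromatisation, and the phenol oxygen so regenerated adds to the iminium or aldehyde carbon (future C2), so that hydrolysis releases lactol 16 and the catalyst. The closest known reaction type is the diarylprolinol-silyl-ether-catalysed Michael addition/hemiacetalisation (formal [4+2]) of aldehydes with ortho-quinone methides generated in situ from 2-(sulfonylalkyl)phenols. Ring C is closed by a 6-exo-trig attack of O1 on C2, the whole being a stepwise formal [4+2] and not a concerted cycloaddition. C3 is set by the catalyst, whose diphenyl(silyloxy)methyl group shields one face of the anti E-enamine so that the (S)-amine should deliver the 3S configuration (aryl outranks the new benzylic carbon); C2 forms as an anomeric mixture that does not matter because it becomes CH2. The step needs C- over N-alkylation, cross- over self-reaction (aldol of 14, oligomerisation of 15) and configurational integrity of the α-aryl centre; these are secured by slow release of 15 into pre-formed enamine, by the high electrophilicity of the unsubstituted methide, and by fast lactol closure, which masks the enolisable aldehyde.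

Step 13
Reactants: 16 (3S)-3-{3,4-bis[(tert-butyldimethylsilyl)oxy]-2-methoxy-5-(2-methylbut-3-en-2-yl)phenyl}-7-[(triisopropylsilyl)oxy]-3,4-dihydro-2H-chromen-2-ol
Product: 17 (3S)-3-{3,4-bis[(tert-butyldimethylsilyl)oxy]-2-methoxy-5-(2-methylbut-3-en-2-yl)phenyl}-7-[(triisopropylsilyl)oxy]-3,4-dihydro-2H-chromene
Conditions: Et3SiH (5 equiv), BF3·OEt2 (2 equiv), CH2Cl2, −78 °C
Reagents that add atoms: none
Why: Ionic hydrogenation of the lactol (BF3-promoted ionisation to the cyclic oxocarbenium ion, hydride transfer from the silane) should remove the C2 hydroxyl and keep both new ring bonds, and the low temperature and excess silane should outrun loss of the C3 proton, so the stereocentre is retained.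

Step 14
Reactants: 17 (3S)-3-{3,4-bis[(tert-butyldimethylsilyl)oxy]-2-methoxy-5-(2-methylbut-3-en-2-yl)phenyl}-7-[(triisopropylsilyl)oxy]-3,4-dihydro-2H-chromene
Product: 18 (3S)-3-[3,4-dihydroxy-2-methoxy-5-(2-methylbut-3-en-2-yl)phenyl]-3,4-dihydro-2H-chromen-7-ol
Conditions: Bu4NF (4 equiv), AcOH (4 equiv), degassed THF, 0 °C, argon
Reagents that add atoms: none
Why: Buffered fluoride should cleave all three aryl silyl ethers in one operation without acid (which could cyclise the ortho-allyl phenol) or free base (which would expose the catechol to air oxidation).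

**Compound list**

1 | 2,4-dihydroxybenzaldehyde | O=Cc1ccc(O)cc1O | starting material
2 | 2-hydroxy-4-[(triisopropylsilyl)oxy]benzaldehyde | O=Cc1ccc(O[Si](C(C)C)(C(C)C)C(C)C)cc1O | intermediate
3 | 2-(hydroxymethyl)-5-[(triisopropylsilyl)oxy]phenol | OCc1ccc(O[Si](C(C)C)(C(C)C)C(C)C)cc1O | intermediate
4 | 2-[(4-methylbenzenesulfonyl)methyl]-5-[(triisopropylsilyl)oxy]phenol | Cc1ccc(cc1)S(=O)(=O)Cc1ccc(O[Si](C(C)C)(C(C)C)C(C)C)cc1O | intermediate
5 | 2,3,4-trihydroxybenzaldehyde | O=Cc1ccc(O)c(O)c1O | starting material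
6 | 4-hydroxy-2,2-diphenyl-1,3-benzodioxole-5-carbaldehyde | O=Cc1ccc2OC(c3ccccc3)(c3ccccc3)Oc2c1O | intermediate
7 | 4-methoxy-2,2-diphenyl-1,3-benzodioxole-5-carbaldehyde | O=Cc1ccc2OC(c3ccccc3)(c3ccccc3)Oc2c1OC | intermediate
8 | 3,4-dihydroxy-2-methoxybenzaldehyde | COc1c(C=O)ccc(O)c1O | intermediate
9 | 3-hydroxy-2-methoxy-4-[(3-methylbut-2-en-1-yl)oxy]benzaldehyde | COc1c(C=O)ccc(OCC=C(C)C)c1O | intermediate
10 | 5-hydroxy-6-methoxy-3-(2-methylbut-3-en-2-yl)-4-oxocyclohexa-1,5-diene-1-carbaldehyde (ortho-dienone, racemic) | O=CC1=CC(C(C)(C)C=C)C(=O)C(O)=C1OC | intermediate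
11 | 3,4-dihydroxy-2-methoxy-5-(2-methylbut-3-en-2-yl)benzaldehyde | COc1c(C=O)cc(C(C)(C)C=C)c(O)c1O | intermediate
12 | 3,4-bis[(tert-butyldimethylsilyl)oxy]-2-methoxy-5-(2-methylbut-3-en-2-yl)benzaldehyde | COc1c(C=O)cc(C(C)(C)C=C)c(O[Si](C)(C)C(C)(C)C)c1O[Si](C)(C)C(C)(C)C | intermediate
13 | 1,2-bis[(tert-butyldimethylsilyl)oxy]-3-methoxy-4-(2-methoxyethenyl)-6-(2-methylbut-3-en-2-yl)benzene (E/Z mixture) | COC=Cc1cc(C(C)(C)C=C)c(O[Si](C)(C)C(C)(C)C)c(O[Si](C)(C)C(C)(C)C)c1OC | intermediate
14 | 2-{3,4-bis[(tert-butyldimethylsilyl)oxy]-2-methoxy-5-(2-methylbut-3-en-2-yl)phenyl}acetaldehyde | O=CCc1cc(C(C)(C)C=C)c(O[Si](C)(C)C(C)(C)C)c(O[Si](C)(C)C(C)(C)C)c1OC | intermediate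
15 | 6-methylidene-3-[(triisopropylsilyl)oxy]cyclohexa-2,4-dien-1-one (ortho-quinone methide) | C=C1C=CC(O[Si](C(C)C)(C(C)C)C(C)C)=CC1=O | intermediate
16 | (3S)-3-{3,4-bis[(tert-butyldimethylsilyl)oxy]-2-methoxy-5-(2-methylbut-3-en-2-yl)phenyl}-7-[(triisopropylsilyl)oxy]-3,4-dihydro-2H-chromen-2-ol (both C2 epimers) | C=CC(C)(C)c1cc([C@H]2C(O)Oc3cc(O[Si](C(C)C)(C(C)C)C(C)C)ccc3C2)c(OC)c(O[Si](C)(C)C(C)(C)C)c1O[Si](C)(C)C(C)(C)C | intermediate
17 | (3S)-3-{3,4-bis[(tert-butyldimethylsilyl)oxy]-2-methoxy-5-(2-methylbut-3-en-2-yl)phenyl}-7-[(triisopropylsilyl)oxy]-3,4-dihydro-2H-chromene | C=CC(C)(C)c1cc([C@H]2COc3cc(O[Si](C(C)C)(C(C)C)C(C)C)ccc3C2)c(OC)c(O[Si](C)(C)C(C)(C)C)c1O[Si](C)(C)C(C)(C)C | intermediate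
18 | (3S)-3-[3,4-dihydroxy-2-methoxy-5-(2-methylbut-3-en-2-yl)phenyl]-3,4-dihydro-2H-chromen-7-ol | C=CC(C)(C)c1cc([C@H]2COc3cc(O)ccc3C2)c(OC)c(O)c1O | target

**Step count.** Total: 14 steps. Longest linear sequence: 11 steps (5 to 18, steps 4–14); fragment A (steps 1–3) is convergent.

**Steps most likely to fail**

1. Step 12. The α-aryl centre may lose enantiopurity by renewed enamine or enol formation before or after lactol closure, the amine may be N-alkylated by the methide, and self-aldolisation of the aldehyde or oligomerisation of the methide may outrun the cross-reaction. The fallback replaces the catalytic annulation by an auxiliary-controlled enolate alkylation followed by ring closure; it sets out from 14 and 3, comes back at 17 and so also bypasses step 13. Pinnick oxidation of 14 (NaClO2, NaH2PO4, 2-methylbut-2-ene, t-BuOH/H2O) should give the arylacetic acid F1. This is coupled through its pivalic mixed anhydride (PivCl, Et3N, then LiCl) with (4S)-4-benzyl-1,3-oxazolidin-2-one to the N-acyl oxazolidinone F2. In parallel, 3 is O-allylated at the phenol (allyl bromide, K2CO3, acetone) to the allyl ether alcohol F3 and brominated under Appel conditions (CBr4, PPh3, CH2Cl2, 0 °C) to the benzyl bromide F4. Alkylation of the sodium Z-enolate of F2 (NaN(SiMe3)2, THF, −78 °C) with F4, anti to the benzyl group of the auxiliary, should give the (2S)-configured imide F5. LiBH4 (THF/MeOH, 0 °C) removes the auxiliary to give the primary alcohol F6, and Pd(PPh3)4 with morpholine cleaves the allyl ether to the phenol alcohol F7. Mitsunobu cyclisation (PPh3, DIAD, THF, 0 °C) then closes ring C to 17.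

2. Step 8. At the temperature of the rearrangement the prenyl ether may fragment, the new allyl group may isomerise further (abnormal Claisen pathway through a spirocyclopropane), or the ortho-allyl phenol may cyclise onto the alkene. The fallback installs the group by cross-coupling; it sets out from 7 and comes back at 11. Bromination of 7 (NBS, MeCN, rt) para to the methoxy group should give the aryl bromide F8. A γ-selective Suzuki–Miyaura coupling with potassium trifluoro(3-methylbut-2-en-1-yl)borate (Pd(OAc)2, 1,1'-bis(di-tert-butylphosphino)ferrocene, K2CO3, THF/H2O, 60 °C) should give the 1,1-dimethylallyl arene F9. Ketal hydrolysis (AcOH/H2O, 80 °C) gives 11.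

3. Step 11. The electron-rich arylacetaldehyde may enolise, self-condense or oxidise during aqueous acid hydrolysis, and prolonged acid may start to cleave silyl ethers. The fallback reaches 14 without aqueous acid; it sets out from 12 and comes back at 14. Corey–Chaykovsky epoxidation (trimethylsulfonium iodide, KN(SiMe3)2, THF, 0 °C) should give the aryl oxirane F10. Meinwald rearrangement (ZnI2 cat., CH2Cl2, 0 °C; benzylic ring opening and 1,2-hydride shift) isomerises it to 14, whose solution is taken directly into step 12.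

**Further compounds**

F1 | step 12 | 2-{3,4-bis[(tert-butyldimethylsilyl)oxy]-2-methoxy-5-(2-methylbut-3-en-2-yl)phenyl}acetic acid | OC(=O)Cc1cc(C(C)(C)C=C)c(O[Si](C)(C)C(C)(C)C)c(O[Si](C)(C)C(C)(C)C)c1OC
F2 | step 12 | (4S)-4-benzyl-3-(2-{3,4-bis[(tert-butyldimethylsilyl)oxy]-2-methoxy-5-(2-methylbut-3-en-2-yl)phenyl}acetyl)-1,3-oxazolidin-2-one | O=C(Cc1cc(C(C)(C)C=C)c(O[Si](C)(C)C(C)(C)C)c(O[Si](C)(C)C(C)(C)C)c1OC)N1[C@@H](Cc2ccccc2)COC1=O
F3 | step 12 | {2-(prop-2-en-1-yloxy)-4-[(triisopropylsilyl)oxy]phenyl}methanol | OCc1ccc(O[Si](C(C)C)(C(C)C)C(C)C)cc1OCC=C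
F4 | step 12 | [4-(bromomethyl)-3-(prop-2-en-1-yloxy)phenoxy]triisopropylsilane | BrCc1ccc(O[Si](C(C)C)(C(C)C)C(C)C)cc1OCC=C
F5 | step 12 | (4S)-4-benzyl-3-[(2S)-2-{3,4-bis[(tert-butyldimethylsilyl)oxy]-2-methoxy-5-(2-methylbut-3-en-2-yl)phenyl}-3-{2-(prop-2-en-1-yloxy)-4-[(triisopropylsilyl)oxy]phenyl}propanoyl]-1,3-oxazolidin-2-one | C=CC(C)(C)c1cc([C@@H](C(=O)N2[C@@H](Cc3ccccc3)COC2=O)Cc2ccc(O[Si](C(C)C)(C(C)C)C(C)C)cc2OCC=C)c(OC)c(O[Si](C)(C)C(C)(C)C)c1O[Si](C)(C)C(C)(C)C
F6 | step 12 | (2S)-2-{3,4-bis[(tert-butyldimethylsilyl)oxy]-2-methoxy-5-(2-methylbut-3-en-2-yl)phenyl}-3-{2-(prop-2-en-1-yloxy)-4-[(triisopropylsilyl)oxy]phenyl}propan-1-ol | C=CC(C)(C)c1cc([C@@H](CO)Cc2ccc(O[Si](C(C)C)(C(C)C)C(C)C)cc2OCC=C)c(OC)c(O[Si](C)(C)C(C)(C)C)c1O[Si](C)(C)C(C)(C)C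
F7 | step 12 | 2-[(2S)-2-{3,4-bis[(tert-butyldimethylsilyl)oxy]-2-methoxy-5-(2-methylbut-3-en-2-yl)phenyl}-3-hydroxypropyl]-5-[(triisopropylsilyl)oxy]phenol | C=CC(C)(C)c1cc([C@@H](CO)Cc2ccc(O[Si](C(C)C)(C(C)C)C(C)C)cc2O)c(OC)c(O[Si](C)(C)C(C)(C)C)c1O[Si](C)(C)C(C)(C)C
F8 | step 8 | 7-bromo-4-methoxy-2,2-diphenyl-1,3-benzodioxole-5-carbaldehyde | O=Cc1cc(Br)c2OC(c3ccccc3)(c3ccccc3)Oc2c1OC
F9 | step 8 | 4-methoxy-7-(2-methylbut-3-en-2-yl)-2,2-diphenyl-1,3-benzodioxole-5-carbaldehyde | O=Cc1cc(C(C)(C)C=C)c2OC(c3ccccc3)(c3ccccc3)Oc2c1OC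
F10 | step 11 | 2-{3,4-bis[(tert-butyldimethylsilyl)oxy]-2-methoxy-5-(2-methylbut-3-en-2-yl)phenyl}oxirane (racemic) | C=CC(C)(C)c1cc(C2CO2)c(OC)c(O[Si](C)(C)C(C)(C)C)c1O[Si](C)(C)C(C)(C)C
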